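The beta run held 13.1 % product and 0.5 % idle complex at 25.0 min, which with 0.05 mol% catalyst is 272 turnovers, so the reading gives a turnover frequency, the product and idle complex made per catalyst per minute, of 10.9 min⁻¹.

in all of them: catalyst 0.05 mol%

| run | solid substrate | coupling partner | remark | time |
|---|---|---|---|---|
| beta | 20 mM | 1.3 equiv | run made earlier |  |
| gamma | 20 mM | 2.1 equiv | run made earlier |  |
| theta | 30 mM | 0.95 equiv | run made earlier |  |
| flask | 20 mM | 0.950 equiv |  | 30 min |

| run | time / min | product / % | idle complex / % | solid substrate / % |
|---|---|---|---|---|
| beta | 2.00 | 0 | 0 | 97.3 |
| beta | 4.00 | 1.8 | 0.1 | 96.5 |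
| beta | 10.0 | 4.8 | 0 | 92.4 |
| beta | 25.0 | 13.1 | 0.5 | 84.5 |
| gamma | 2.00 | 2.9 | 2.2 | 97.2 |
| gamma | 4.00 | 2.8 | 0 | 96.6 |
| gamma | 10.0 | 6.9 | 0 | 92.8 |
| gamma | 25.0 | 18.0 | 0 | 82.2 |
| theta | 3.00 | 0 | 0 | 98.7 |
| theta | 8.00 | 2.8 | 0 | 96.2 |
| theta | 15.0 | 7.4 | 0 | 94.3 |
| theta | 25.0 | 9.3 | 0 | 88.7 |

(standard deviation of a reading: 1 percentage point)

- amounts and yields of product count idle complex too
- given per volume of solution although it is solid: solid substrate
- the earlier runs were read with a standard deviation of 1 percentage point
- at the start none of the solid substrate is in solution

- Thursday's: doubling the amount of catalyst, all else as stated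
- Wednesday's: doubling the solubility of the solid substrate, all else as stated
- Saturday's: doubling the amount of coupling partner, all else as stated
- Tuesday's: doubling the dissolution coefficient of the solid substrate, all else as stated

- product and idle complex together at 30 min, in percent of the solid substrate charged
- the change that raises the amount of product and idle complex together at 30 min, in percent of the solid substrate charged most ("none" if none brings more than 2 percentage points) (Thursday's / Wednesday's / Saturday's / Tuesday's / none)
- amount of product and idle complex together at 30 min, in percent of the solid substrate charged, after Tuesday's

The asked flask differs from beta in its coupling partner, 0.950 equiv against 1.3 equiv, and in its time, and two extreme versions of it can be reckoned in the head. If dissolution of the solid substrate is the rate-limiting step, the frequency ignores [coupling partner] and stays as read: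

y(high) = frequency × time × loading = 16.3 %

At the other extreme the frequency is proportional to [coupling partner]:

y(low) = y(high) × 0.950 / 1.3 = 11.9 %

The gamma run places the flask between these, since its coupling partner stands at 1.62 times beta's while its product and idle complex stand at 1.32 times. Those two readings give an order in coupling partner of 0.584, and so this reckoning commits to:

y = y(high) × (0.950 / 1.3)^0.584 = 13.6 %

The forecast says 13.5 %, with Wednesday's as the best change and 17 % after Tuesday's, on the grounds: “I treated this as dissolution and reaction in series”.

The flask gives 12.3 %, inside the bracket, and 15.9 % after Tuesday's, while Wednesday's adds the most, 11 percentage points.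

    starting material + coupling partner + catalyst → catalyst + product (k = 16000 L² mol⁻² s⁻¹)
    solid substrate ⇌ starting material, rate k2*(cs2 - [starting material]) while solid is left; crystals form when [starting material] > cs2 (solubility = 1.00 mM, k = 0.00340 s⁻¹)
    catalyst + product ⇌ idle complex, settled at all times (K = 39.0 L mol⁻¹)

The neighbouring flask has 5.0 mM solid substrate, with equivalents, loading and time held, so its [coupling partner] and its catalyst fall with the charge: the frequency read in beta, taken proportional to [coupling partner], puts its lower end at 2.98 %, while the same millimoles per litre dissolved as in beta, now spread over less catalyst, raise the frequency with the ratio of the charges and put its upper end at 65.3 %. That neighbouring flask gives 5.30 %, inside its bracket, a frequency of 3.53 min⁻¹.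

The readings were generated by integration for substances that don't exist, noise included.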